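**Plan**

1. Locants: unprimed = 3‑arylchroman core (ring A benzo, ring C pyran); primed = dimethylchromene unit (ring B benzo, ring D pyran). Retrosynthetic cuts, in order: the two benzyl ethers; the ring D carbinol C3' back to the C3'=C4' alkene; C4–O (inverted, then back to the C4 ketone); ring C at C2–C3 and O1–C8a, releasing formaldehyde and a 2‑fluorodeoxybenzoin; the C3–C4 bond, giving two benzaldehydes.
2. Enabling feature: at the isoflavanone level C3 lies between the C4 carbonyl and ring B, so it is an acidic, enolizable carbon. C8a of ring A is ortho to the same carbonyl and meta to the C7 oxygen, so a fluoride there leaves by addition–elimination. O1–C2 is one formaldehyde, so aldol at C3 plus O‑arylation at C8a should close ring C in one flask (formal [4+2] annulation).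
3. Forward order: ring D is fused onto ring B (chromenylation); rings A and B are joined through C3–C4 (enamine olefination, hydrolysis); ring C is closed by the annulation; then reduction, C4 inversion, ring D oxygenation and debenzylation.
4. Stereochemistry: C3 is left labile at the ketone stage on purpose. Transfer hydrogenation under dynamic kinetic resolution sets C3 (R) and C4 (R), cis; Mitsunobu inversion makes C4 (S), 3,4‑trans. C3' (R) comes from epoxidation with (R,R)-(salen)MnCl and hydride opening at benzylic C4'.

Key step: step 6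

Assumption: the sense of induction of the two catalyst‑controlled steps is taken from the established models (aryl alkyl ketones for the TsDPEN catalyst, 2,2‑dimethylchromene for the salen catalyst); if either proved opposite, the enantiomeric catalyst would be used.

**Route**

Step 1
Reactants: 1 2,4-dihydroxybenzaldehyde; 2 3-methylbut-2-enal
Product: 4 5-hydroxy-2,2-dimethyl-2H-chromene-6-carbaldehyde, via ortho-quinone methide 3 (not isolated)
Conditions: pyridine, 120 °C
Reagents that add atoms: none
Why: Knoevenagel-type condensation of the enal at the carbon between the two hydroxyls of the chelated acylresorcinol (the C2 hydroxyl is hydrogen-bonded to the formyl group, the C4 hydroxyl is free) should give 3, whose oxa-6π electrocyclization closes ring D as the angular 2,2-dimethyl-2H-chromene (chromenylation of acylresorcinols).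

Step 2
Reactants: 4 5-hydroxy-2,2-dimethyl-2H-chromene-6-carbaldehyde
Product: 5 5-(benzyloxy)-2,2-dimethyl-2H-chromene-6-carbaldehyde
Conditions: BnBr, K2CO3, DMF, 60 °C
Reagents that add atoms: benzyl bromide, BrCc1ccccc1
Why: Williamson etherification of the chelated phenol, with benzyl chosen because it should survive base, transfer hydrogenation, Mitsunobu conditions, hypochlorite and hydride and leave at the end by neutral hydrogenolysis.

Step 3
Reactants: 6 2-fluoro-4-hydroxybenzaldehyde
Product: 7 4-(benzyloxy)-2-fluorobenzaldehyde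
Conditions: BnBr, K2CO3, DMF, 23 °C
Reagents that add atoms: benzyl bromide, BrCc1ccccc1
Why: Williamson etherification, in which O-alkylation of the phenoxide should be far faster at room temperature than any displacement of the aryl fluoride.

Step 4
Reactants: 7 4-(benzyloxy)-2-fluorobenzaldehyde
Product: 9 diphenyl {[4-(benzyloxy)-2-fluorophenyl](phenylamino)methyl}phosphonate (racemic), via N-aryl imine 8 (not isolated)
Conditions: PhNH2, (PhO)2P(O)H, i-PrOH, 23 °C
Reagents that add atoms: aniline, Nc1ccccc1; diphenyl phosphite, O=[PH](Oc1ccccc1)Oc1ccccc1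
Why: Kabachnik–Fields reaction (condensation to imine 8, then addition of the phosphite P–H across C=N); the new stereocenter is racemic and irrelevant because it becomes sp2 in step 5.

Step 5
Reactants: 9 diphenyl {[4-(benzyloxy)-2-fluorophenyl](phenylamino)methyl}phosphonate; 5 5-(benzyloxy)-2,2-dimethyl-2H-chromene-6-carbaldehyde
Product: 11 1-[4-(benzyloxy)-2-fluorophenyl]-2-[5-(benzyloxy)-2,2-dimethyl-2H-chromen-6-yl]ethan-1-one, via N-phenyl enamine 10 (not isolated)
Conditions: Cs2CO3, THF/i-PrOH (4:1), 23 °C; then 1 M HCl (aq), 23 °C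
Reagents that add atoms: water, O
Why: Horner–Wadsworth–Emmons olefination of the α-aminophosphonate carbanion with aldehyde 5 should give enamine 10, and its acid hydrolysis places the carbonyl on the former ring A aldehyde carbon (deoxybenzoin synthesis through α-aminophosphonates), leaving the chromene alkene and the aryl fluoride untouched.

Step 6
Reactants: 11 1-[4-(benzyloxy)-2-fluorophenyl]-2-[5-(benzyloxy)-2,2-dimethyl-2H-chromen-6-yl]ethan-1-one
Product: 13 7-(benzyloxy)-3-[5-(benzyloxy)-2,2-dimethyl-2H-chromen-6-yl]chroman-4-one (racemic at C3), via aldol adduct 12 (not isolated)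
Conditions: (CH2O)n (1.3 equiv), Cs2CO3 (1.5 equiv), wet DMSO, Ar, 25 °C then 70 °C
Reagents that add atoms: paraformaldehyde, depolymerized in the flask to formaldehyde, C=O
Why: Proposed new method: carbonate enolizes C3 of 11 (flanked by the C4 ketone and ring B), the enolate adds to formaldehyde to give aldol alkoxide 12, and this primary alkoxide attacks C8a of ring A, ortho to the C4 carbonyl, through a Meisenheimer intermediate that expels fluoride, so that C2–C3 and O1–C8a form in one flask. The closest known reaction types are the base-mediated hydroxymethylation of deoxybenzoins with formaldehyde, domino aldol/SNAr annulations of 2-fluoroaryl carbonyl compounds, and alkoxide or enolate O-cyclizations onto 2-fluoroaryl ketones that give chromanones and chromones; their combination with formaldehyde as the two-atom C–O component is untested. Ring C closes by a polar six-membered addition–elimination at an aromatic carbon, formally 6-endo-trig with respect to the C8a=C4a–C4=O vinylogous acyl fluoride. The only new stereocenter, C3, forms racemic and is deliberately not controlled, because it stays enolizable next to the C4 ketone and is set in step 7. The step needs a single C-hydroxymethylation and O-arylation at C8a only: aldol addition, dehydration to the α-methylene ketone (reversed by the water present) and a second hydroxymethylation are all reversible, whereas fluoride loss is not, so these equilibria should drain into 13. The ortho relation of fluoride to the C4 carbonyl and the meta relation of the C7 benzyloxy group to C8a make C8a the one electrophilic aryl carbon, and argon is used because deoxybenzoin enolates autoxidize.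

Step 7
Reactants: 13 7-(benzyloxy)-3-[5-(benzyloxy)-2,2-dimethyl-2H-chromen-6-yl]chroman-4-one
Product: 14 (3R,4R)-7-(benzyloxy)-3-[5-(benzyloxy)-2,2-dimethyl-2H-chromen-6-yl]chroman-4-ol (3,4-cis)
Conditions: RuCl(p-cymene)[(R,R)-TsDPEN] (2 mol%), HCO2H/Et3N (5:2), EtOAc, 40 °C
Reagents that add atoms: none
Why: Noyori–Ikariya asymmetric transfer hydrogenation under dynamic kinetic resolution: C3 should epimerize through the enol faster than the ketone is reduced, and the (R,R)-catalyst should deliver hydride to one face of C4 (4R, as for aryl alkyl ketones) of the C3 epimer that leads to the cis alcohol, so both enantiomers of 13 funnel into (3R,4R)-14 while the chromene alkene is left alone.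

Step 8
Reactants: 14 (3R,4R)-7-(benzyloxy)-3-[5-(benzyloxy)-2,2-dimethyl-2H-chromen-6-yl]chroman-4-ol
Product: 15 (3R,4S)-7-(benzyloxy)-3-[5-(benzyloxy)-2,2-dimethyl-2H-chromen-6-yl]chroman-4-yl benzoate (3,4-trans)
Conditions: PhCO2H, PPh3, DIAD, toluene, −20 to 0 °C
Reagents that add atoms: benzoic acid, O=C(O)c1ccccc1
Why: Mitsunobu esterification, in which benzoate displaces the C4 alkoxyphosphonium with inversion to give C4 (S) and the 3,4-trans relationship without touching C3, and the ester then masks the benzylic alcohol during the oxidation in step 9.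

Step 9
Reactants: 15 (3R,4S)-7-(benzyloxy)-3-[5-(benzyloxy)-2,2-dimethyl-2H-chromen-6-yl]chroman-4-yl benzoate
Product: 16 (3R,4S)-7-(benzyloxy)-3-[(3R,4R)-5-(benzyloxy)-3,4-epoxy-2,2-dimethylchroman-6-yl]chroman-4-yl benzoate
Conditions: (R,R)-(salen)MnCl [(R,R)-N,N'-bis(3,5-di-tert-butylsalicylidene)cyclohexane-1,2-diamine manganese chloride] (5 mol%), 4-phenylpyridine N-oxide (20 mol%), NaOCl (aq, pH 11.3), CH2Cl2, 0 °C
Reagents that add atoms: sodium hypochlorite, [Na+].[O-]Cl
Why: Jacobsen–Katsuki epoxidation of the cis-disubstituted, aryl-conjugated C3'=C4' alkene of a 2,2-dimethylchromene, the benchmark substrate class, where the (R,R)-catalyst should set the (3'R,4'R)-epoxide under catalyst control while benzoate and benzyl ethers are inert to buffered hypochlorite.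

Step 10
Reactants: 16 (3R,4S)-7-(benzyloxy)-3-[(3R,4R)-5-(benzyloxy)-3,4-epoxy-2,2-dimethylchroman-6-yl]chroman-4-yl benzoate
Product: 17 (3R,4S)-7-(benzyloxy)-3-[(3R)-5-(benzyloxy)-3-hydroxy-2,2-dimethylchroman-6-yl]chroman-4-ol
Conditions: LiAlH4, THF, −20 to 0 °C; aqueous NaOH work-up
Reagents that add atoms: none
Why: Hydride epoxide opening and ester reduction in one flask: hydride should attack the benzylic C4' (C3' is shielded by the quaternary C2'), so the C3'–O bond and its R configuration are kept, and the benzoate is cleaved at the acyl carbon without touching C4.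

Step 11
Reactants: 17 (3R,4S)-7-(benzyloxy)-3-[(3R)-5-(benzyloxy)-3-hydroxy-2,2-dimethylchroman-6-yl]chroman-4-ol
Product: 18 (3R,4S)-3-[(3R)-3,5-dihydroxy-2,2-dimethylchroman-6-yl]chroman-4,7-diol (target)
Conditions: H2 (1 atm), Pd/C, EtOAc/EtOH, NaHCO3 (solid), 23 °C, short reaction time
Reagents that add atoms: none
Why: Catalytic hydrogenolysis of the two aryl benzyl ethers, run briefly and acid-free so that the benzylic C4–OH is neither hydrogenolysed nor displaced by the freed C5' phenol, and no stereocenter is touched.

**Compound list**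

1 | 2,4-dihydroxybenzaldehyde | O=Cc1ccc(O)cc1O | starting material
2 | 3-methylbut-2-enal | CC(C)=CC=O | starting material
3 | 2-hydroxy-3-(3-methylbut-2-en-1-ylidene)-4-oxocyclohexa-1,5-diene-1-carbaldehyde (ortho-quinone methide, not isolated) | O=C1C=CC(C=O)=C(O)C1=CC=C(C)C | intermediate
4 | 5-hydroxy-2,2-dimethyl-2H-chromene-6-carbaldehyde | CC1(C)C=Cc2c(O)c(C=O)ccc2O1 | intermediate
5 | 5-(benzyloxy)-2,2-dimethyl-2H-chromene-6-carbaldehyde | CC1(C)C=Cc2c(OCc3ccccc3)c(C=O)ccc2O1 | intermediate
6 | 2-fluoro-4-hydroxybenzaldehyde | O=Cc1ccc(O)cc1F | starting material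
7 | 4-(benzyloxy)-2-fluorobenzaldehyde | O=Cc1ccc(OCc2ccccc2)cc1F | intermediate
8 | (E)-N-[4-(benzyloxy)-2-fluorobenzylidene]aniline (not isolated) | Fc1cc(OCc2ccccc2)ccc1/C=N/c1ccccc1 | intermediate
9 | diphenyl {[4-(benzyloxy)-2-fluorophenyl](phenylamino)methyl}phosphonate (racemic) | O=P(Oc1ccccc1)(Oc1ccccc1)C(Nc1ccccc1)c1ccc(OCc2ccccc2)cc1F | intermediate
10 | 1-[4-(benzyloxy)-2-fluorophenyl]-2-[5-(benzyloxy)-2,2-dimethyl-2H-chromen-6-yl]-N-phenylethen-1-amine (enamine, alkene geometry not defined, not isolated) | Fc1cc(OCc2ccccc2)ccc1C(Nc1ccccc1)=Cc1ccc2OC(C)(C)C=Cc2c1OCc1ccccc1 | intermediate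
11 | 1-[4-(benzyloxy)-2-fluorophenyl]-2-[5-(benzyloxy)-2,2-dimethyl-2H-chromen-6-yl]ethan-1-one | O=C(Cc1ccc2OC(C)(C)C=Cc2c1OCc1ccccc1)c1ccc(OCc2ccccc2)cc1F | intermediate
12 | 1-[4-(benzyloxy)-2-fluorophenyl]-2-[5-(benzyloxy)-2,2-dimethyl-2H-chromen-6-yl]-3-hydroxypropan-1-one (racemic aldol adduct, not isolated) | O=C(C(CO)c1ccc2OC(C)(C)C=Cc2c1OCc1ccccc1)c1ccc(OCc2ccccc2)cc1F | intermediate
13 | 7-(benzyloxy)-3-[5-(benzyloxy)-2,2-dimethyl-2H-chromen-6-yl]chroman-4-one (racemic, C3 labile) | O=C1c2ccc(OCc3ccccc3)cc2OCC1c1ccc2OC(C)(C)C=Cc2c1OCc1ccccc1 | intermediate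
14 | (3R,4R)-7-(benzyloxy)-3-[5-(benzyloxy)-2,2-dimethyl-2H-chromen-6-yl]chroman-4-ol | CC1(C)Oc2ccc([C@@H]3COc4cc(OCc5ccccc5)ccc4[C@@H]3O)c(OCc3ccccc3)c2C=C1 | intermediate
15 | (3R,4S)-7-(benzyloxy)-3-[5-(benzyloxy)-2,2-dimethyl-2H-chromen-6-yl]chroman-4-yl benzoate | CC1(C)Oc2ccc([C@@H]3COc4cc(OCc5ccccc5)ccc4[C@H]3OC(=O)c3ccccc3)c(OCc3ccccc3)c2C=C1 | intermediate
16 | (3R,4S)-7-(benzyloxy)-3-[(3R,4R)-5-(benzyloxy)-3,4-epoxy-2,2-dimethylchroman-6-yl]chroman-4-yl benzoate | CC1(C)Oc2ccc([C@@H]3COc4cc(OCc5ccccc5)ccc4[C@H]3OC(=O)c3ccccc3)c(OCc3ccccc3)c2[C@@H]2[C@H]1O2 | intermediate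
17 | (3R,4S)-7-(benzyloxy)-3-[(3R)-5-(benzyloxy)-3-hydroxy-2,2-dimethylchroman-6-yl]chroman-4-ol | CC1(C)Oc2ccc([C@@H]3COc4cc(OCc5ccccc5)ccc4[C@H]3O)c(OCc3ccccc3)c2C[C@H]1O | intermediate
18 | (3R,4S)-3-[(3R)-3,5-dihydroxy-2,2-dimethylchroman-6-yl]chroman-4,7-diol | CC1(C)Oc2ccc([C@@H]3COc4cc(O)ccc4[C@H]3O)c(O)c2C[C@H]1O | target

**Step count and risks**

Total step count: 11. Longest linear sequence: 9 steps (steps 1, 2 and 5 to 11 from compound 1; the branch from compound 6 through steps 3, 4 and 5 to 11 is equally long).

Steps most likely to fail: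

Step 6 (proposed new method). Retro-aldol, dehydration and over-hydroxymethylation may outrun ring closure, or enolization of the aldol adduct may switch off the C4 carbonyl as an activator so that fluoride displacement stalls. The fallback uses known chemistry and sets out from 11. Claisen C-formylation with ethyl formate and NaH (THF, 0 to 23 °C) would give the sodium enolate of 1-[4-(benzyloxy)-2-fluorophenyl]-2-[5-(benzyloxy)-2,2-dimethyl-2H-chromen-6-yl]-3-hydroxyprop-2-en-1-one F1, a stabilized oxygen nucleophile that can neither revert nor dehydrate. Heating in DMF (80 °C) would let the enolate oxygen displace the ortho fluoride, the established O-cyclization of 1-(2-fluoroaryl)-1,3-dicarbonyl compounds to chromones, giving 7-(benzyloxy)-3-[5-(benzyloxy)-2,2-dimethyl-2H-chromen-6-yl]-4H-chromen-4-one F2. Conjugate reduction of F2 with LiBH(s-Bu)3 in THF at −78 °C and protonation of the enolate comes back to the route at 13.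

Step 8. The alkoxyphosphonium at the para-alkoxybenzylic C4 may ionize, giving elimination toward the 3-aryl-2H-chromene or incomplete inversion. The fallback sets out from 14 and abandons SN2 displacement for a deliberately ionizing, stereoconvergent capture. Cl3CCN with catalytic DBU (CH2Cl2, 0 °C) would give (3R,4R)-7-(benzyloxy)-3-[5-(benzyloxy)-2,2-dimethyl-2H-chromen-6-yl]chroman-4-yl 2,2,2-trichloroacetimidate F3. Benzoic acid in CH2Cl2 at −40 °C would then protonate the imidate, and the resulting C4 ion pair should be captured by benzoate anti to the C3 aryl group, the usual 3,4-trans preference of flavan-type C4 cations. This comes back to the route at 15.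

Step 10. Aluminium species may ionize the electron-rich benzylic epoxide, and a 1,2-hydride shift to the chroman-3-one followed by unselective re-reduction would erode the C3' configuration. The fallback sets out from 16 and opens the epoxide by a single-electron path without a cation. Cp2TiCl (trivalent titanium, made in the flask from Cp2TiCl2 and Zn) with 1,4-cyclohexadiene in THF at 23 °C should cleave the C4'–O bond homolytically to the benzylic radical, which takes up a hydrogen atom and leaves the C3'–O bond untouched. This would give (3R,4S)-7-(benzyloxy)-3-[(3R)-5-(benzyloxy)-3-hydroxy-2,2-dimethylchroman-6-yl]chroman-4-yl benzoate F4. Methanolysis of the benzoate (K2CO3, MeOH, 23 °C) comes back to the route at 17.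

Further compounds
F1 | step 6 | 1-[4-(benzyloxy)-2-fluorophenyl]-2-[5-(benzyloxy)-2,2-dimethyl-2H-chromen-6-yl]-3-hydroxyprop-2-en-1-one (enol form, geometry not defined) | O=C(C(=CO)c1ccc2OC(C)(C)C=Cc2c1OCc1ccccc1)c1ccc(OCc2ccccc2)cc1F
F2 | step 6 | 7-(benzyloxy)-3-[5-(benzyloxy)-2,2-dimethyl-2H-chromen-6-yl]-4H-chromen-4-one | O=c1c(-c2ccc3OC(C)(C)C=Cc3c2OCc2ccccc2)coc2cc(OCc3ccccc3)ccc12
F3 | step 8 | (3R,4R)-7-(benzyloxy)-3-[5-(benzyloxy)-2,2-dimethyl-2H-chromen-6-yl]chroman-4-yl 2,2,2-trichloroacetimidate | CC1(C)Oc2ccc([C@@H]3COc4cc(OCc5ccccc5)ccc4[C@@H]3OC(=N)C(Cl)(Cl)Cl)c(OCc3ccccc3)c2C=C1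
F4 | step 10 | (3R,4S)-7-(benzyloxy)-3-[(3R)-5-(benzyloxy)-3-hydroxy-2,2-dimethylchroman-6-yl]chroman-4-yl benzoate | CC1(C)Oc2ccc([C@@H]3COc4cc(OCc5ccccc5)ccc4[C@H]3OC(=O)c3ccccc3)c(OCc3ccccc3)c2C[C@H]1O
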